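The ratio to watch is 0.334 at the end of the elm run. This target share, the target formed per starting material consumed, reads 0.341 at the first elm reading, 0.335 at the end of the cedar run, and 0.315 at the end of the oak run, which has half the elm reagent. Target is therefore reckoned as share times conversion.

| flask | starting material | reagent | remark | time |
|---|---|---|---|---|
| elm | 0.055 M | 0.0715 M | run made earlier |  |
| oak | 0.055 M | 0.036 M | run made earlier |  |
| cedar | 0.055 M | 0.054 M | run made earlier |  |
| south-west | 0.055 M (fed, over 2.00 min) | 0.0715 M | a stirred flask in which starting material is dosed at a steady rate over 2.00 min without added volume, worked up at 2.5 min | 2.5 min |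
| north-west | 0.055 M | 0.0715 M | one stirred flow tank at steady state, fed with the mixture as stated, mean residence time 25.0 min |  |
| north | 0.055 M | 0.0715 M | a closed flask charged with all of it at once and left for 2.5 min | 2.5 min |
| south | 0.055 M | 0.0715 M | a single well-mixed tank run continuously and read at steady state, 2.5 min in it on average |  |

elm run (percent of the starting material charged)

| time / min | target / % | starting material / % |
|---|---|---|
| 0.200 | 4.5 | 86.8 |
| 0.417 | 7.9 | 75.2 |
| 0.667 | 11.8 | 65.2 |
| 1.33 | 17.4 | 46.1 |
| 2.50 | 23.7 | 29.1 |

oak run (percent of the starting material charged)

| time / s | target / % | starting material / % |
|---|---|---|
| 10.0 | 1.4 | 94.2 |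
| 15.0 | 2.7 | 91.2 |
| 25.0 | 4.4 | 86.3 |
| 50.0 | 7.5 | 77.0 |
| 90.0 | 10.6 | 66.3 |

cedar run (percent of the starting material charged)

| time / s | target / % | starting material / % |
|---|---|---|
| 10.0 | 2.8 | 91.4 |
| 25.0 | 6.5 | 80.3 |
| 40.0 | 9.3 | 71.6 |
| 60.0 | 12.5 | 63.3 |
| 90.0 | 15.3 | 54.3 |

(standard deviation of a reading: 0.3 percentage points)

- the set-up with the highest amount of target at the outlet or at the end, in percent of the starting material put in ("none" if the first two lie within 2 percentage points) (south-west / north-west / north / south / none)
- amount of target at the outlet or at the end, in percent of the starting material put in, south-west
- amount of target at the outlet or at the end, in percent of the starting material put in, north-west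
- amount of target at the outlet or at the end, in percent of the starting material put in, north
- amount of target at the outlet or at the end, in percent of the starting material put in, south

- the stated concentrations are those of everything mixed, before any reaction; amounts are the same in each set-up
- the numbers in the tables scatter with a standard deviation of 0.3 percentage points
- the feed brings no volume worth counting
- the earlier runs were made in a closed, stirred flask

Starting material is lost at first at 0.660 min⁻¹ in the elm run and 0.348 min⁻¹ in the oak run, so the rate is taken as k·c(starting material)·c(reagent). With one reagent consumed per starting material, the end of the elm run gives k = 10.8 M⁻¹ min⁻¹, and the end of the oak run gives 11.0 M⁻¹ min⁻¹. In the charge asked about, starting material is the limiting reagent, and in the north flask and both tanks c(reagent) stays above c(starting material) by 0.01650 M.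

The north flask repeats the elm charge, so its target curve can be drawn from these values. It starts with a slope of 0.258 min⁻¹ as a fraction of the charge. A conversion of 0.5 is reckoned at 1.16 min, with target near 16.7%. Target would cross starting material at 25.1% each, at 2.94 min, which is later than the 2.5 min of the north flask, so north ends before the crossing, as the last elm reading does. The level reckoned for full conversion of the starting material lies at 33.4% of the charge.

The last elm reading gives north 23.7%. The tank balance, c(starting material) from cA − c = kτ·c·(c + excess), gives 0.0257 M and target 17.8% for south. For north-west it gives 0.007377 M and target 28.9%, more than north. In south-west, the last of the dose has 0.500 min in the flask, less than the 2.5 min of north.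

The forecast, which states “Target per starting material consumed stays near 0.33 in all runs”, gives 18.1% for south-west, 28.6% for north-west, 23.5% for north and 17.6% for south, with north-west best; its north-west figure lies 0.30 percentage points below the one reckoned above.

The simulation gives 18.0% for south-west, 28.5% for north-west, 23.3% for north and 17.5% for south, with north-west best.

    starting material + reagent → target (k = 0.0590 M⁻¹ s⁻¹)
    starting material + reagent → isomer of the product (k = 0.120 M⁻¹ s⁻¹)

In the north flask, both steps ran side by side while starting material and reagent were present, with half-lives, each step alone at the charged concentrations, of 2.7 min to target and 1.3 min to isomer of the product, and the end held 23.3% target beside 47.4% isomer of the product, a target share of 0.330. In the north-west tank, the same pair ran at 0.00741 M starting material, 13.5% of the charge left the outlet unreacted, and the share 0.334 of the 86.5% consumed is 28.9%, where the outlet held 28.5% target.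

The readings come from a simulation from invented constants, noise included.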